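Numbering as for carotenoids: ring B (cyclohexane-1,2-diol) = C1–C6 with chain C7–C15; ring A (cyclohexenol) = C1'–C6' with chain C7'–C15'. The last disconnection is the C8'–C9' bond between the alkyne carbon and the methyl-bearing alkene carbon: Sonogashira union of the unprotected ring A alkyne 23 (C11) with the unprotected iodo-octaene 17 (C29), which gives the target directly.
Enabling feature: the C7'≡C8' triple bond sits on C6' of ring A, so ring A can carry a terminal ethynyl group whose sp C–H is the only acidic C–H, and C9' is the trisubstituted sp2 end of the octaene, where an (E)-C–I bond stores the 9'E geometry.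
17 comes from C25 aldehyde 11 and (E)-iodophosphonate 15 (Horner–Wadsworth–Emmons, C11'=C12'); 11 comes from C15 phosphonium salt 8 and C10 dialdehyde 9 (Wittig, C11=C12).
8 comes from β-cyclocitral: Sharpless epoxidation and anti hydrolysis of the C5–C6 epoxide set both ring B stereocentres, then Wittig, vinyl Grignard addition and allylic transposition build C7–C11; 23 comes from (4R,6R)-actinol (C3' from the chiral pool) by enol triflate formation and Sonogashira ethynylation.
Ring order: no carbocycle is formed; ring B and ring A are bought as six-membered rings (ring B is elaborated first, ring A is joined last), and the only ring made is the transient oxirane on C5–C6.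

Key step: step 15

Remark: 7 is used as a mixture of epimers at its side-chain carbinol carbon, since this centre becomes sp2 in step 6; the ring B descriptors change between 4 and 5 only because the CIP priorities change.

Step 1
Reactants: 1 β-cyclocitral (2,6,6-trimethylcyclohex-1-ene-1-carbaldehyde)
Product: 2 β-cyclogeraniol ((2,6,6-trimethylcyclohex-1-en-1-yl)methanol)
Conditions: NaBH4, MeOH, 0 °C
Reagents that add atoms: none
Why: Borohydride 1,2-reduction of the hindered enal should give the primary allylic alcohol that the titanium tartrate catalyst of the next step needs as its anchoring group, and no stereocentre is formed.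

Step 2
Reactants: 2 β-cyclogeraniol
Product: 3 [(1S,6S)-2,2,6-trimethyl-7-oxabicyclo[4.1.0]heptan-1-yl]methanol
Conditions: Ti(OiPr)4 (10 mol%), L-(+)-diethyl tartrate (12 mol%), t-BuOOH, 4 Å MS, CH2Cl2, −20 °C
Reagents that add atoms: tert-butyl hydroperoxide, CC(C)(C)OO
Why: Katsuki–Sharpless asymmetric epoxidation: the allylic alcohol binds to the titanium tartrate complex and, with L-(+)-diethyl tartrate, oxygen should be delivered to the alkene face that gives the (1S,6S)-epoxide (the sense that gives (2S,3S)-epoxides from acyclic allylic alcohols), the cis ring fusion setting both new stereocentres at once.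

Step 3
Reactants: 3 [(1S,6S)-2,2,6-trimethyl-7-oxabicyclo[4.1.0]heptan-1-yl]methanol
Product: 4 (1S,2R)-1-(hydroxymethyl)-2,6,6-trimethylcyclohexane-1,2-diol
Conditions: HClO4 (cat.), THF/H2O, 0 °C → rt
Reagents that add atoms: water, O
Why: Acid-catalysed hydrolysis of a 2,3-epoxy alcohol is an SN2-like opening at the distal carbon, so water should attack the methyl-bearing tertiary carbon with inversion (the other epoxide carbon is neopentylic and deactivated by the adjacent CH2OH group) while the C–O bond at the carbinol-bearing carbon is retained, which gives the trans-diol with the (1S,2R) configuration that corresponds to (5R,6R) in the target.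

Step 4
Reactants: 4 (1S,2R)-1-(hydroxymethyl)-2,6,6-trimethylcyclohexane-1,2-diol
Product: 6 (3E)-4-[(1R,2R)-1,2-dihydroxy-2,6,6-trimethylcyclohexyl]but-3-en-2-one, via dihydroxy aldehyde 5 (not isolated)
Conditions: SO3·pyridine, DMSO, iPr2NEt, CH2Cl2, 0 °C; then Ph3P=CHC(O)CH3, rt → 40 °C
Reagents that add atoms: (acetylmethylene)triphenylphosphorane, CC(=O)C=P(c1ccccc1)(c1ccccc1)c1ccccc1
Why: Parikh–Doering oxidation acts only on the primary alcohol, and trapping the hindered tertiary α-hydroxy aldehyde in the same flask with a non-basic stabilised ylide (Wittig reaction) should give the (E)-enone before an α-ketol shift can intervene; the two ring stereocentres are not involved.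

Step 5
Reactants: 6 (3E)-4-[(1R,2R)-1,2-dihydroxy-2,6,6-trimethylcyclohexyl]but-3-en-2-one
Product: 7 (1R,2R)-1-[(1E)-3-hydroxy-3-methylpenta-1,4-dien-1-yl]-2,6,6-trimethylcyclohexane-1,2-diol (both epimers at the side-chain carbinol)
Conditions: CH2=CHMgBr (4 equiv), THF, −20 → 0 °C; aq. NH4Cl
Reagents that add atoms: vinylmagnesium bromide, C=C[Mg]Br
Why: Grignard 1,2-addition to the enone carbonyl is favoured because the β-carbon is shielded by the fully substituted ring carbon next to it; the new tertiary carbinol centre is formed without control, which is of no consequence because it becomes sp2 in step 6.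

Step 6
Reactants: 7 (1R,2R)-1-[(1E)-3-hydroxy-3-methylpenta-1,4-dien-1-yl]-2,6,6-trimethylcyclohexane-1,2-diol
Product: 8 [(2E,4E)-5-[(1R,2R)-1,2-dihydroxy-2,6,6-trimethylcyclohexyl]-3-methylpenta-2,4-dien-1-yl]triphenylphosphonium bromide
Conditions: PPh3·HBr, MeOH, 0 °C → rt, dark; crystallisation
Reagents that add atoms: triphenylphosphine hydrobromide, [Br-].[PH+](c1ccccc1)(c1ccccc1)c1ccccc1
Why: Allylic transposition of a tertiary vinyl carbinol with PPh3·HBr (the standard entry to C15 Wittig salts from ionone-type vinyl carbinols): ionisation at the doubly allylic carbinol carbon and capture of the pentadienyl cation by PPh3 at its unhindered primary end should give the conjugated (2E,4E)-phosphonium salt under thermodynamic control, the buffered acid being too weak to ionise the ring diol.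

Step 7
Reactants: 8 [(2E,4E)-5-[(1R,2R)-1,2-dihydroxy-2,6,6-trimethylcyclohexyl]-3-methylpenta-2,4-dien-1-yl]triphenylphosphonium bromide; 9 (2E,4E,6E)-2,7-dimethylocta-2,4,6-trienedial
Product: 11 (2E,4E,6E,8E,10E,12E)-13-[(1R,2R)-1,2-dihydroxy-2,6,6-trimethylcyclohexyl]-2,7,11-trimethyltrideca-2,4,6,8,10,12-hexaenal, via phosphonium ylide 10 (not isolated)
Conditions: 9 (3 equiv), NaOMe, MeOH/CH2Cl2, 0 °C → rt; then EtOH, 70 °C, dark
Reagents that add atoms: none
Why: Wittig olefination with the symmetrical dialdehyde in excess should stop at mono-condensation, the semistabilised allylic ylide giving the new C11=C12 bond mainly as E and the sterically strained 11Z isomer being converted to E on gentle heating.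

Step 8
Reactants: 12 but-2-yn-1-ol
Product: 14 (2E)-3-iodobut-2-en-1-ol, via alkenylzirconocene 13 (not isolated)
Conditions: Cp2Zr(H)Cl (2.3 equiv), THF, rt, dark; then I2, 0 °C; aq. HCl
Reagents that add atoms: iodine, II
Why: Hydrozirconation–iodination: after the hydroxyl group is masked as its zirconium alkoxide, syn addition of Zr–H under equilibrating conditions should place zirconium on the less hindered methyl-bearing alkyne carbon, and iodinolysis with retention should give the (E)-iodoalkene in which iodine is trans to the CH2OH group.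

Step 9
Reactants: 14 (2E)-3-iodobut-2-en-1-ol
Product: 15 diethyl [(2E)-3-iodobut-2-en-1-yl]phosphonate
Conditions: P(OEt)3, ZnI2, THF, reflux
Reagents that add atoms: triethyl phosphite, CCOP(OCC)OCC
Why: ZnI2-mediated one-flask phosphonylation of an allylic alcohol (transesterification to the mixed phosphite followed by a Michaelis–Arbuzov-type rearrangement) should give the allylic phosphonate without touching the alkenyl iodide or its geometry.

Step 10
Reactants: 11 the C25 hexaenal; 15 diethyl [(2E)-3-iodobut-2-en-1-yl]phosphonate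
Product: 17 (1R,2R)-1-[(1E,3E,5E,7E,9E,11E,13E,15E)-16-iodo-3,7,12-trimethylheptadeca-1,3,5,7,9,11,13,15-octaen-1-yl]-2,6,6-trimethylcyclohexane-1,2-diol, via sodium phosphonate carbanion 16 (not isolated)
Conditions: 15, NaN(SiMe3)2, THF, −78 °C; then 11, −78 → 0 °C, dark
Reagents that add atoms: none
Why: Horner–Wadsworth–Emmons olefination of the polyenal with the allylic phosphonate carbanion should form the C11'=C12' bond E-selectively at low temperature; the tertiary hydroxyl groups are not acidic enough to quench the carbanion, and the (E)-iodoalkene resists base because iodine has no anti-periplanar vinylic hydrogen.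

Step 11
Reactants: 18 (4R,6R)-4-hydroxy-2,2,6-trimethylcyclohexan-1-one ((4R,6R)-actinol)
Product: 19 (4R,6R)-4-[(tert-butyldimethylsilyl)oxy]-2,2,6-trimethylcyclohexan-1-one
Conditions: TBSCl, imidazole, DMF, rt
Reagents that add atoms: tert-butyldimethylsilyl chloride, CC(C)(C)[Si](C)(C)Cl
Why: Silylation of the secondary alcohol (TBS ether) is needed so that the ketone can be enolised and triflated in the next step; the stereocentres are untouched.

Step 12
Reactants: 19 (4R,6R)-4-[(tert-butyldimethylsilyl)oxy]-2,2,6-trimethylcyclohexan-1-one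
Product: 21 (4R)-4-[(tert-butyldimethylsilyl)oxy]-2,6,6-trimethylcyclohex-1-en-1-yl trifluoromethanesulfonate, via lithium enolate 20 (not isolated)
Conditions: LiN(iPr)2, THF, −78 → 0 °C; then PhNTf2, 0 °C → rt; aq. NH4Cl
Reagents that add atoms: N-phenylbis(trifluoromethanesulfonimide), O=S(=O)(N(c1ccccc1)S(=O)(=O)C(F)(F)F)C(F)(F)F
Why: Enolisation can occur only towards the methyl-bearing α-carbon because the other α-carbon is quaternary, and O-sulfonylation of the lithium enolate with PhNTf2 should give the tetrasubstituted enol triflate, the α-stereocentre being deliberately converted to sp2.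

Step 13
Reactants: 21 (4R)-4-[(tert-butyldimethylsilyl)oxy]-2,6,6-trimethylcyclohex-1-en-1-yl trifluoromethanesulfonate
Product: 22 tert-butyldimethyl{[(1R)-3,5,5-trimethyl-4-[(trimethylsilyl)ethynyl]cyclohex-3-en-1-yl]oxy}silane
Conditions: HC≡CSiMe3, Pd(PPh3)4 (5 mol%), CuI (10 mol%), Et3N, DMF, 60 °C
Reagents that add atoms: ethynyltrimethylsilane, C#C[Si](C)(C)C
Why: Sonogashira coupling of the enol triflate with trimethylsilylacetylene should install the ethynyl unit (C7'≡C8') on ring A.

Step 14
Reactants: 22 tert-butyldimethyl{[(1R)-3,5,5-trimethyl-4-[(trimethylsilyl)ethynyl]cyclohex-3-en-1-yl]oxy}silane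
Product: 23 (1R)-4-ethynyl-3,5,5-trimethylcyclohex-3-en-1-ol
Conditions: Bu4NF, THF, 0 °C → rt
Reagents that add atoms: none
Why: Fluoride-induced desilylation should cleave both the alkynyl C–Si bond and the silyl ether in one operation to give the free ethynyl carbinol.

Step 15
Reactants: 17 the C29 iodo-octaene diol; 23 (1R)-4-ethynyl-3,5,5-trimethylcyclohex-3-en-1-ol
Product: 24 (1R,2R)-1-[(1E,3E,5E,7E,9E,11E,13E,15E)-18-[(4R)-4-hydroxy-2,6,6-trimethylcyclohex-1-en-1-yl]-3,7,12,16-tetramethyloctadeca-1,3,5,7,9,11,13,15-octaen-17-yn-1-yl]-2,6,6-trimethylcyclohexane-1,2-diol (CNP0289733.1)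
Conditions: Pd(PPh3)4 (5 mol%), CuI (10 mol%), iPr2NH, THF, degassed, dark, rt
Reagents that add atoms: none
Why: Zerovalent palladium inserts into the C(sp2)–I bond of 17 with retention, the ethynyl C–H of 23 is metalated by the copper co-catalyst in the presence of the amine and handed to palladium, and reductive elimination forms the C8'–C9' bond (Sonogashira coupling). The closest known reaction type is the Sonogashira coupling of hindered cyclohexenyl alkynes of this kind with (E)-2-iodoalkenes. No ring is closed and no stereocentre is created; the three existing stereocentres are remote and untouched. The 9'E geometry is controlled by the configuration of the iodoalkene, which is transferred stereospecifically. The step needs chemoselectivity for cross-coupling over oxidative alkyne dimerisation and over E/Z scrambling of the octaene; the high reactivity of the alkenyl iodide secures this by allowing room temperature, exclusion of oxygen and light, and an amine base that leaves the three free hydroxyl groups alone. In this one operation the C40 skeleton and the whole conjugated chromophore are completed and the target is obtained without any later deprotection.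

Compound list
1 | β-cyclocitral (2,6,6-trimethylcyclohex-1-ene-1-carbaldehyde) | CC1=C(C=O)C(C)(C)CCC1 | starting material
2 | β-cyclogeraniol ((2,6,6-trimethylcyclohex-1-en-1-yl)methanol) | CC1=C(CO)C(C)(C)CCC1 | intermediate
3 | [(1S,6S)-2,2,6-trimethyl-7-oxabicyclo[4.1.0]heptan-1-yl]methanol | OC[C@]12O[C@@]1(C)CCCC2(C)C | intermediate
4 | (1S,2R)-1-(hydroxymethyl)-2,6,6-trimethylcyclohexane-1,2-diol | OC[C@@]1(O)C(C)(C)CCC[C@@]1(C)O | intermediate
5 | (1R,2R)-1,2-dihydroxy-2,6,6-trimethylcyclohexane-1-carbaldehyde | O=C[C@@]1(O)C(C)(C)CCC[C@@]1(C)O | intermediate (not isolated)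
6 | (3E)-4-[(1R,2R)-1,2-dihydroxy-2,6,6-trimethylcyclohexyl]but-3-en-2-one | CC(=O)/C=C/[C@@]1(O)C(C)(C)CCC[C@@]1(C)O | intermediate
7 | (1R,2R)-1-[(1E)-3-hydroxy-3-methylpenta-1,4-dien-1-yl]-2,6,6-trimethylcyclohexane-1,2-diol (both epimers at the side-chain carbinol) | C=CC(C)(O)/C=C/[C@@]1(O)C(C)(C)CCC[C@@]1(C)O | intermediate
8 | [(2E,4E)-5-[(1R,2R)-1,2-dihydroxy-2,6,6-trimethylcyclohexyl]-3-methylpenta-2,4-dien-1-yl]triphenylphosphonium bromide | C/C(=C\C[P+](c1ccccc1)(c1ccccc1)c1ccccc1)/C=C/[C@@]1(O)C(C)(C)CCC[C@@]1(C)O.[Br-] | intermediate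
9 | (2E,4E,6E)-2,7-dimethylocta-2,4,6-trienedial (C10 dialdehyde) | O=C/C(C)=C/C=C/C=C(C)/C=O | starting material
10 | (1R,2R)-2,6,6-trimethyl-1-[(1E,3E)-3-methyl-5-(triphenylphosphoranylidene)penta-1,3-dien-1-yl]cyclohexane-1,2-diol (ylide of 8) | C/C(=C\C=P(c1ccccc1)(c1ccccc1)c1ccccc1)/C=C/[C@@]1(O)C(C)(C)CCC[C@@]1(C)O | intermediate (not isolated)
11 | (2E,4E,6E,8E,10E,12E)-13-[(1R,2R)-1,2-dihydroxy-2,6,6-trimethylcyclohexyl]-2,7,11-trimethyltrideca-2,4,6,8,10,12-hexaenal | O=C/C(C)=C/C=C/C=C(C)/C=C/C=C(C)/C=C/[C@@]1(O)C(C)(C)CCC[C@@]1(C)O | intermediate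
12 | but-2-yn-1-ol | CC#CCO | starting material
13 | chlorobis(cyclopentadienyl)zirconium (2E)-3-[chlorobis(cyclopentadienyl)zirconio]but-2-en-1-olate (alkenylzirconocene of the zirconium alkoxide) | C/C(=C\CO[Zr](Cl)(C1C=CC=C1)C1C=CC=C1)/[Zr](Cl)(C1C=CC=C1)C1C=CC=C1 | intermediate (not isolated)
14 | (2E)-3-iodobut-2-en-1-ol | C/C(I)=C\CO | intermediate
15 | diethyl [(2E)-3-iodobut-2-en-1-yl]phosphonate | CCOP(=O)(OCC)C/C=C(C)/I | intermediate
16 | sodium salt of the α-carbanion of 15 | [Na+].CCOP(=O)(OCC)[CH-]/C=C(C)/I | intermediate (not isolated)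
17 | (1R,2R)-1-[(1E,3E,5E,7E,9E,11E,13E,15E)-16-iodo-3,7,12-trimethylheptadeca-1,3,5,7,9,11,13,15-octaen-1-yl]-2,6,6-trimethylcyclohexane-1,2-diol | I/C(C)=C/C=C/C(C)=C/C=C/C=C(C)/C=C/C=C(C)/C=C/[C@@]1(O)C(C)(C)CCC[C@@]1(C)O | intermediate
18 | (4R,6R)-4-hydroxy-2,2,6-trimethylcyclohexan-1-one ((4R,6R)-actinol) | O=C1C(C)(C)C[C@H](O)C[C@H]1C | starting material
19 | (4R,6R)-4-[(tert-butyldimethylsilyl)oxy]-2,2,6-trimethylcyclohexan-1-one | O=C1C(C)(C)C[C@H](O[Si](C)(C)C(C)(C)C)C[C@H]1C | intermediate
20 | lithium (4R)-4-[(tert-butyldimethylsilyl)oxy]-2,6,6-trimethylcyclohex-1-en-1-olate | CC1=C(O[Li])C(C)(C)C[C@H](O[Si](C)(C)C(C)(C)C)C1 | intermediate (not isolated)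
21 | (4R)-4-[(tert-butyldimethylsilyl)oxy]-2,6,6-trimethylcyclohex-1-en-1-yl trifluoromethanesulfonate | CC1=C(OS(=O)(=O)C(F)(F)F)C(C)(C)C[C@H](O[Si](C)(C)C(C)(C)C)C1 | intermediate
22 | tert-butyldimethyl{[(1R)-3,5,5-trimethyl-4-[(trimethylsilyl)ethynyl]cyclohex-3-en-1-yl]oxy}silane | CC1=C(C#C[Si](C)(C)C)C(C)(C)C[C@H](O[Si](C)(C)C(C)(C)C)C1 | intermediate
23 | (1R)-4-ethynyl-3,5,5-trimethylcyclohex-3-en-1-ol | CC1=C(C#C)C(C)(C)C[C@H](O)C1 | intermediate
24 | (1R,2R)-1-[(1E,3E,5E,7E,9E,11E,13E,15E)-18-[(4R)-4-hydroxy-2,6,6-trimethylcyclohex-1-en-1-yl]-3,7,12,16-tetramethyloctadeca-1,3,5,7,9,11,13,15-octaen-17-yn-1-yl]-2,6,6-trimethylcyclohexane-1,2-diol (CNP0289733.1) | CC1=C(C#C/C(C)=C/C=C/C(C)=C/C=C/C=C(C)/C=C/C=C(C)/C=C/[C@@]2(O)C(C)(C)CCC[C@@]2(C)O)C(C)(C)C[C@H](O)C1 | target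

Total step count: 15. Longest linear sequence: 9 steps (steps 1–7, 10 and 15, from 1 to 24).

Steps most likely to fail

Step 15. What may go wrong: decomposition or E/Z isomerisation of the iodo-octaene under Pd/Cu catalysis, or oxidative dimerisation of the alkyne outrunning the cross-coupling. The fallback reverses the order of the last two bond formations, so that the sp–sp2 coupling is done on the small, robust iodide and no iodopolyene is handled. It sets out from alkyne 23 and iodophosphonate 15: Sonogashira coupling (Pd(PPh3)4, CuI, iPr2NH, THF, rt) should give diethyl [(2E)-5-[(4R)-4-hydroxy-2,6,6-trimethylcyclohex-1-en-1-yl]-3-methylpent-2-en-4-yn-1-yl]phosphonate F1. Its dianion (NaN(SiMe3)2, THF, −78 °C) is then condensed with aldehyde 11 in a Horner–Wadsworth–Emmons reaction that forms C11'=C12' and comes back to the route at target 24.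

Step 6. What may go wrong: ionisation at the tertiary allylic ring carbinol or a pinacol-type shift of the ring diol under the acidic conditions, competing with salt formation, and loss of geometric purity at C9=C10. The fallback sets out from enone 6 and comes back at salt 8 through operations that are all neutral or basic. Horner–Wadsworth–Emmons reaction of 6 with triethyl phosphonoacetate (NaH, THF) should give ethyl (2E,4E)-5-[(1R,2R)-1,2-dihydroxy-2,6,6-trimethylcyclohexyl]-3-methylpenta-2,4-dienoate F2, from which the 9Z isomer is removed by chromatography. Reduction with iBu2AlH (CH2Cl2, −78 °C) should give (1R,2R)-1-[(1E,3E)-5-hydroxy-3-methylpenta-1,3-dien-1-yl]-2,6,6-trimethylcyclohexane-1,2-diol F3. Appel bromination of the primary allylic alcohol (CBr4, PPh3, CH2Cl2, −20 °C) should give (1R,2R)-1-[(1E,3E)-5-bromo-3-methylpenta-1,3-dien-1-yl]-2,6,6-trimethylcyclohexane-1,2-diol F4, and quaternisation with PPh3 (EtOAc, rt) returns to 8.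

Step 4. What may go wrong: α-ketol rearrangement or slow olefination of the free, hindered α-hydroxy aldehyde before the ylide traps it. The fallback sets out from triol 4 and comes back at enone 6, with the tertiary hydroxyl groups silylated so that no free α-hydroxy aldehyde is ever present. Persilylation (Me3SiOTf, 2,6-lutidine, CH2Cl2, 0 °C) should give (1S,2R)-2,6,6-trimethyl-1,2-bis[(trimethylsilyl)oxy]-1-{[(trimethylsilyl)oxy]methyl}cyclohexane F5. Swern oxidation ((COCl)2, DMSO, Et3N, CH2Cl2, −78 → −20 °C) converts the primary silyl ether directly into the aldehyde (1R,2R)-2,6,6-trimethyl-1,2-bis[(trimethylsilyl)oxy]cyclohexane-1-carbaldehyde F6 while the tertiary silyl ethers stay. Wittig reaction with Ph3P=CHC(O)CH3 (toluene, 60 °C) should give (3E)-4-[(1R,2R)-2,6,6-trimethyl-1,2-bis[(trimethylsilyl)oxy]cyclohexyl]but-3-en-2-one F7, and methanolysis (K2CO3, MeOH, rt) returns to 6.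

Further compounds
F1 | step 15 | diethyl [(2E)-5-[(4R)-4-hydroxy-2,6,6-trimethylcyclohex-1-en-1-yl]-3-methylpent-2-en-4-yn-1-yl]phosphonate | CC1=C(C#C/C(C)=C/CP(=O)(OCC)OCC)C(C)(C)C[C@H](O)C1
F2 | step 6 | ethyl (2E,4E)-5-[(1R,2R)-1,2-dihydroxy-2,6,6-trimethylcyclohexyl]-3-methylpenta-2,4-dienoate | CCOC(=O)/C=C(C)/C=C/[C@@]1(O)C(C)(C)CCC[C@@]1(C)O
F3 | step 6 | (1R,2R)-1-[(1E,3E)-5-hydroxy-3-methylpenta-1,3-dien-1-yl]-2,6,6-trimethylcyclohexane-1,2-diol | OC/C=C(C)/C=C/[C@@]1(O)C(C)(C)CCC[C@@]1(C)O
F4 | step 6 | (1R,2R)-1-[(1E,3E)-5-bromo-3-methylpenta-1,3-dien-1-yl]-2,6,6-trimethylcyclohexane-1,2-diol | BrC/C=C(C)/C=C/[C@@]1(O)C(C)(C)CCC[C@@]1(C)O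
F5 | step 4 | (1S,2R)-2,6,6-trimethyl-1,2-bis[(trimethylsilyl)oxy]-1-{[(trimethylsilyl)oxy]methyl}cyclohexane | C[Si](C)(C)OC[C@@]1(O[Si](C)(C)C)C(C)(C)CCC[C@@]1(C)O[Si](C)(C)C
F6 | step 4 | (1R,2R)-2,6,6-trimethyl-1,2-bis[(trimethylsilyl)oxy]cyclohexane-1-carbaldehyde | O=C[C@@]1(O[Si](C)(C)C)C(C)(C)CCC[C@@]1(C)O[Si](C)(C)C
F7 | step 4 | (3E)-4-[(1R,2R)-2,6,6-trimethyl-1,2-bis[(trimethylsilyl)oxy]cyclohexyl]but-3-en-2-one | CC(=O)/C=C/[C@@]1(O[Si](C)(C)C)C(C)(C)CCC[C@@]1(C)O[Si](C)(C)C
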